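## The problem

The target is a trans-fused hydroazulene diester. A cyclopentane (C6–C7–C8–C9–C10) shares the C6–C10 bond with a cycloheptene (C1–C2–C3–C4–C5–C6–C10). In this local numbering, used throughout, C1 carries the 4-methoxybenzoate, C3 the vinylic methyl, C5 the acetate, C6 the angular methyl, and C9 the hydroxyl and the isopropyl group; the compound is (1S,5S,6S,9R,10S).

Five stereocentres surround the ring fusion. Two are fully substituted: the all-carbon quaternary C6 and the tertiary carbinol C9, whose hydroxyl is cis to the C6 methyl and trans to H10.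

C6 cannot be corrected once made, so it has to come first and with absolute control. It can then steer C9 through the two faces of a C9=C10 alkene. C9 and C6 together fix C10 thermodynamically, the C9 hydroxyl and C10 direct an addition to a C1 aldehyde by chelation, and the axial C6 methyl directs hydride to a C5 ketone.

Several features will not survive rough treatment. The tertiary β-hydroxy carbonyl array C9–C10–C1 can undergo retro-aldol cleavage or dehydration whenever C1 is a carbonyl. The allylic C5 acetate can ionise or eliminate. The C3=C4 alkene forbids late hydrogenolysis. The two different esters on two secondary carbinols must be introduced one at a time.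

The feature that opens the route is the substitution pattern of the cyclopentane: a methyl and a one-carbon branch on C6, a three-carbon branch on C9 and the exocyclic C1 on C10. This is a p-menthane ring less one carbon. If C1 is put back between C6 and C10, the six-membered ring of a 2-alkylated dihydrocarvone appears with C1 as its carbonyl carbon.

## Retrosynthesis

**Acetate and C5.** Target 29 is opened at the acetate. Acetylation of allylic alcohol 28 ends the route, because the tertiary C9 hydroxyl does not compete and the 4-methoxybenzoate is already in place. The C5–H bond of 28 is then cut back to enone 27. The alternative, adding C4 to a C5 aldehyde with control, asks an α-quaternary aldehyde to distinguish a methyl from a ring methylene, which is a weak Felkin–Anh bias. Inside the ring the angular methyl is axial and next to the carbonyl, so a 1,2-selective hydride reduction should enter anti to it.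

**Seven-membered ring.** Enone 27 is traced through allylic alcohols 26 to dienes 25 by cutting C3=C4 (ring-closing metathesis). Dienes 25 come from aldehyde 23 and vinylmagnesium bromide 24. Two neighbouring cuts were weighed:
- Closing C1–C2 by a vinylogous aldol reaction of a C5 dienolate onto a C1 aldehyde. The α-carbon of that dienolate would close a five-membered ring instead, and the product is a retro-aldol-prone aldol.
- Closing C4–C5 by an organometallic addition. This creates C5 in the ring-forming event with no controlling element.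

The metathesis cut leaves a monocyclic cyclopentane with two arms. It asks the catalyst only to join a monosubstituted and a 1,1-disubstituted alkene beside a quaternary centre, in the presence of free hydroxyls and an aryl ester.

**C1–C2 bond and the anisoate.** Aldehyde 23 comes from silyl ether 21 by desilylation (22) and oxidation. Ester 21 comes from diol 19 and 4-methoxybenzoyl chloride 20; the acylation is selective because only one of the two hydroxyls is secondary. Diol 19 is cut at C1–C2 into β-hydroxy aldehyde 17 and 3-bromo-2-methylprop-1-ene 18. The C9 hydroxyl and the aldehyde oxygen can bind one metal; in that chelate the quaternary C6 blocks one face of C1 and the nucleophile enters beside H10, which gives 1S. A non-chelating addition would have to choose between two fully substituted α-neighbours and has no clear bias. The forward reaction must therefore tolerate and use the free hydroxyl, which points to a Barbier-type allylation in water.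

**C9–O and C10–H.** Aldehyde 17 is the C10 epimer of 16, which comes from hydroxy ester 15, epoxy ester 14 and enoate 13. The bonds cut are C9–O and C10–H.
- A carbon nucleophile added to a C9 ketone would be the classical way to this carbinol, but it would require removing the three-carbon branch that the chiral pool supplies.
- Oxygen delivered to C9 while C10 is sp3 enters anti to C1, which is the wrong face.
- With C10 sp2 the two faces differ only at C6. The one hydroxyl that could direct an epoxidation, on C5, sits on the wrong side, so C5 is made bulky instead and the peracid is sent past the methyl group.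

One-electron opening of 14 keeps the C9–O bond. C10 is then set by equilibration of the aldehyde, where the isomer needed has the formyl group trans to both large neighbours.

**Unsaturation.** Enoate 13 comes from saturated ester 11 by selenenylation (12) and selenoxide elimination; C9–H is the only β-hydrogen. Ester 11 comes from alcohol 10, and 10 from ester 9 by one hydrogenation that saturates the isopropenyl group and removes the benzyl group.

**Cyclopentane (key disconnection).** Ester 9 is cut at C6–C10 and C6 is re-bonded to C1. This gives 2-diazo ketone 6, whose photochemical Wolff rearrangement (through ketene 7) contracts the ring. Building the cyclopentane by alkylation or aldol chemistry would require a new enantioselective construction of C6. The ring contraction imports C6 and the C9 branch from a terpene and asks of the forward step only that the quaternary carbon migrate, which it does with retention.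

**Chiral pool.** Diazo ketone 6 comes from ketone 4 by diazo transfer through trifluoroacetyl ketone 5; only one α-position bears hydrogen. Ketone 4 comes from (R)-carvone 1 and benzyl chloromethyl ether 2 by reductive alkylation through enolate 3. Axial alkylation cis to the isopropenyl group gives the C6 configuration of the target.

## Roads not taken

**Alternative 1: De Mayo photocycloaddition with ring expansion.** The cut removes C2–C3 and C4–C5. The enol of cyclopentane-1,3-dione A1 would add photochemically to allene A2, and retro-aldol opening of the cyclobutanol would give the 3-methylenecycloheptane-1,5-dione A3.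
- Merits: one photochemical operation delivers the seven-membered ring with oxygen at C1 and C5 and the C3 carbon. The five-membered ring would then close by aldol addition of C10 to the unmasked C9 ketone, which makes the tertiary carbinol directly.
- Weak points for this target: the quaternary C6 of A1 has no chiral-pool source and needs its own enantioselective synthesis. A1 is unsymmetrical, so two enols and two orientations of A2 are possible. The two ketones of A3 must be told apart. The exocyclic methylene must be moved to C3=C4 and not to C2=C3, although both positions are conjugated. The aldol closure has no obvious controller for the ring fusion or for C9.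
- Comparison: in ring-forming economy this road is better than the chosen one, which needs a late metathesis. The chosen plan sets against it a C6 centre of secured absolute configuration and a defined chain of stereocontrol from it.

**Alternative 2: Asymmetric conjugate methylation with aldol trapping.** The cut removes C6–CH3 and C10–C1. Copper-catalysed addition of a methylaluminium reagent to cyclopentenone A4 in the presence of a chiral phosphoramidite would set C6, and the aluminium enolate would add to iodoalkenyl aldehyde A5 to give aldol A6.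
- Merits: C6, C10 and C1 arise in one flask. The (Z)-iodoalkene prepares a C4–C5 closure. The C9 ketone remains for addition of the isopropyl group anti to the C10 substituent, which is a more direct and stereochemically more natural entry to the C9 carbinol than the epoxidation and reduction sequence of the chosen plan. The route would also be several steps shorter.
- Weak points: enantioselective conjugate addition that builds a quaternary centre is least developed for cyclopentenones, and here the β-substituent is an acetal. The aldol selectivity at C1 is uncertain. A6 is a retro-aldol-prone β-hydroxy ketone that must survive the addition of a hindered nucleophile to an enolisable ketone. The ring closure creates C5 without clear control.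
- Comparison: the chosen plan sets against the shorter sequence a configuration that does not depend on an untested catalyst–substrate pairing, and bond formations that each have close precedent.

**Alternative 3: Divinylcyclopropane Cope rearrangement.** The cut forms C5–C6 and breaks C1–C3 of cis-divinylcyclopropane A7, giving cycloheptadiene A8.
- Merits: the seven-membered ring, the C3=C4 alkene, a C1 enol ether and the C5/C6 pair arise in one stereospecific thermal step, with C9 already in place. This is the most elegant ring construction of the four.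
- Weak points: the boat transition state must place both the C6 methyl and the C5 acetoxy group on the inside, because the target has them cis. That is the slowest substitution pattern for this rearrangement; it requires a (Z)-enol acetate and invites epimerisation of the cyclopropane at the temperatures needed. A7 is a fully substituted cyclopropane on a tetrasubstituted cyclopentene and would need a long stereospecific synthesis. C10 and C1 still have to be set after hydrolysis of the enol ether.
- Comparison: the chosen plan is longer in its endgame but uses no step whose geometry works against it.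

Key step: step 3

Assumption: the stereodescriptors of the SMILES string are taken as the absolute configuration, (1S,5S,6S,9R,10S) in the local numbering. LiN(SiMe3)2, LiN(iPr)2, SmI2 and CH2=CHMgBr are used as purchased solutions.

## Route

Step 1
Reactants: 1 (R)-carvone; 2 benzyl chloromethyl ether
Product: 4 (2R,5R)-2-[(benzyloxy)methyl]-2-methyl-5-(prop-1-en-2-yl)cyclohexan-1-one, via lithium enolate 3 (not isolated)
Conditions: Li, NH3(l), THF, tBuOH (1 equiv), −78 °C; NH3 removed; then ClCH2OBn, THF, −78 → 0 °C
Reagents that add atoms: benzyl chloromethyl ether, ClCOCc1ccccc1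
Why: Dissolving-metal reduction of the enone gives the regiodefined enolate 3, which is alkylated at the methyl-bearing carbon (reductive alkylation); the electrophile enters axially through a chair-like transition state, cis to the equatorial isopropenyl group, which sets the quaternary centre (C6 of the target) from the carvone stereocentre.

Step 2
Reactants: 4 (2R,5R)-2-[(benzyloxy)methyl]-2-methyl-5-(prop-1-en-2-yl)cyclohexan-1-one
Product: 6 (3S,6R)-6-[(benzyloxy)methyl]-2-diazo-6-methyl-3-(prop-1-en-2-yl)cyclohexan-1-one, via 2-trifluoroacetyl ketone 5 (not isolated)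
Conditions: LiN(SiMe3)2, THF, −78 °C; CF3CO2CH2CF3; then MeSO2N3, Et3N, H2O, MeCN, rt
Reagents that add atoms: methanesulfonyl azide, CS(=O)(=O)N=[N+]=[N-]
Why: Only one α-carbon bears hydrogen, so enolisation and trifluoroacetylation occur there, and detrifluoroacetylative diazo transfer (Regitz-type) should give the diazo ketone without touching the alkene or the benzyl ether; no stereocentre is created.

Step 3
Reactants: 6 (3S,6R)-6-[(benzyloxy)methyl]-2-diazo-6-methyl-3-(prop-1-en-2-yl)cyclohexan-1-one
Product: 9 methyl (1S,2S,5R)-2-[(benzyloxy)methyl]-2-methyl-5-(prop-1-en-2-yl)cyclopentane-1-carboxylate, via cyclopentylidene ketene 7 (not isolated), via C10-epimeric methyl ester 8 (not isolated)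
Conditions: hν (Pyrex-filtered medium-pressure Hg lamp or 365 nm LED), MeOH, 0 °C; then NaOMe (cat.), MeOH, 50 °C
Reagents that add atoms: methanol, CO
Why: Irradiation excites the diazo ketone, which the ring locks s-cis, so that loss of N2 and the 1,2-shift of the quaternary carbon C6 from the carbonyl carbon to the diazo carbon are concerted (photochemical Wolff rearrangement) and give ketene 7. The closest known reaction type is the photochemical Wolff ring contraction of 2-diazocycloalkanones to cycloalkanecarboxylic esters. The cyclopentane is closed not by a cyclisation but by this 1,2-shift, a ring contraction that forms C6–C10 and pushes C1 into an exocyclic position, so rules for ring-closing trajectories do not apply. C6 migrates with retention, so the quaternary centre from step 1 is carried over unchanged, and C9 is not involved. Methanol adds to the ketene and the ester enol ketonises; the new stereocentre C10 is then placed under thermodynamic control by NaOMe, with the ester trans to the isopropenyl group on C9 and to the benzyloxymethyl group on C6, so that any epimer 8 is converted to 9. The step needs regiocontrol of the diazo group, which the quaternary α′-carbon secures, and migration in preference to O–H insertion, 1,2-hydride shift from C9 or reaction at the isopropenyl group, which the concerted path of the s-cis diazo ketone in methanol favours.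

Step 4
Reactants: 9 methyl (1S,2S,5R)-2-[(benzyloxy)methyl]-2-methyl-5-(prop-1-en-2-yl)cyclopentane-1-carboxylate
Product: 10 methyl (1S,2S,5S)-2-(hydroxymethyl)-2-methyl-5-(propan-2-yl)cyclopentane-1-carboxylate
Conditions: H2 (1 atm), Pd/C, EtOAc–MeOH, rt
Reagents that add atoms: none
Why: Heterogeneous hydrogenation saturates the 1,1-disubstituted alkene and hydrogenolyses the benzyl ether in the same operation; no stereocentre is formed, and the trans arrangement of CH2OH and CO2Me on the ring prevents lactonisation.

Step 5
Reactants: 10 methyl (1S,2S,5S)-2-(hydroxymethyl)-2-methyl-5-(propan-2-yl)cyclopentane-1-carboxylate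
Product: 11 methyl (1S,2S,5S)-2-{[(tert-butyldiphenylsilyl)oxy]methyl}-2-methyl-5-(propan-2-yl)cyclopentane-1-carboxylate
Conditions: tBuPh2SiCl, imidazole, DMF, rt
Reagents that add atoms: tert-butyl(chloro)diphenylsilane, CC(C)(C)[Si](Cl)(c1ccccc1)c1ccccc1
Why: Standard silylation of a primary alcohol; the bulky silyl ether protects C5–O through the next steps and makes the C5 arm clearly larger than the C6 methyl for step 7.

Step 6
Reactants: 11 methyl (1S,2S,5S)-2-{[(tert-butyldiphenylsilyl)oxy]methyl}-2-methyl-5-(propan-2-yl)cyclopentane-1-carboxylate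
Product: 13 methyl (5S)-5-{[(tert-butyldiphenylsilyl)oxy]methyl}-5-methyl-2-(propan-2-yl)cyclopent-1-ene-1-carboxylate, via α-phenylselanyl ester 12 (not isolated)
Conditions: LiN(iPr)2, THF, −78 → −40 °C; PhSeBr, −78 °C; then 30% H2O2, pyridine, CH2Cl2, 0 °C → rt
Reagents that add atoms: none
Why: Ester enolate selenenylation followed by selenoxide syn-elimination; PhSeBr should enter on the face of the C6 methyl and H9, the less hindered one, so that selenium and H9 are cis as the elimination requires, and C9–H is the only β-hydrogen, which fixes the C9=C10 position.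

Step 7
Reactants: 13 methyl (5S)-5-{[(tert-butyldiphenylsilyl)oxy]methyl}-5-methyl-2-(propan-2-yl)cyclopent-1-ene-1-carboxylate
Product: 14 methyl (1R,2R,5R)-2-{[(tert-butyldiphenylsilyl)oxy]methyl}-2-methyl-5-(propan-2-yl)-6-oxabicyclo[3.1.0]hexane-1-carboxylate
Conditions: mCPBA, CH2Cl2, 0 °C → rt
Reagents that add atoms: 3-chloroperoxybenzoic acid, OOC(=O)c1cccc(Cl)c1
Why: Peracid (Prilezhaev) epoxidation of the tetrasubstituted enoate; the two faces differ only at the allylic quaternary C6, and the oxidant should pass the methyl group, anti to the CH2OSi(tBu)Ph2 arm, which places the epoxide oxygen, and with it the future C9 oxygen, cis to the C6 methyl.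

Step 8
Reactants: 14 methyl (1R,2R,5R)-2-{[(tert-butyldiphenylsilyl)oxy]methyl}-2-methyl-5-(propan-2-yl)-6-oxabicyclo[3.1.0]hexane-1-carboxylate
Product: 15 methyl (1S,2S,5R)-2-{[(tert-butyldiphenylsilyl)oxy]methyl}-5-hydroxy-2-methyl-5-(propan-2-yl)cyclopentane-1-carboxylate
Conditions: SmI2, THF–HMPA, Me2NCH2CH2OH, 0 °C
Reagents that add atoms: none
Why: One-electron reduction of the α,β-epoxy ester by SmI2 cleaves only the Cα–O bond, so C9 keeps the oxygen and the configuration of the epoxide; the samarium enolate should be protonated at C10 from the open face beside the C6 methyl and the C9 oxygen, which puts the ester cis to isopropyl, an outcome that step 9 corrects.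

Step 9
Reactants: 15 methyl (1S,2S,5R)-2-{[(tert-butyldiphenylsilyl)oxy]methyl}-5-hydroxy-2-methyl-5-(propan-2-yl)cyclopentane-1-carboxylate
Product: 17 (1R,2S,5R)-2-{[(tert-butyldiphenylsilyl)oxy]methyl}-5-hydroxy-2-methyl-5-(propan-2-yl)cyclopentane-1-carbaldehyde, via C10-epimeric aldehyde 16 (not isolated)
Conditions: iBu2AlH, CH2Cl2, −78 °C; aq. potassium sodium tartrate; then DBU (cat.), CH2Cl2, 0 °C → rt
Reagents that add atoms: none
Why: Low-temperature iBu2AlH reduction should stop at the aluminium hemiacetal, which the neighbouring aluminium alkoxide holds, and release aldehyde 16 on work-up; DBU then epimerises C10 through the enol to the isomer with the formyl group trans to isopropyl and to the silyloxymethyl arm, which is favoured thermodynamically and by an O–H···O=C hydrogen bond, so C10 reaches the configuration of the target.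

Step 10
Reactants: 17 (1R,2S,5R)-2-{[(tert-butyldiphenylsilyl)oxy]methyl}-5-hydroxy-2-methyl-5-(propan-2-yl)cyclopentane-1-carbaldehyde; 18 3-bromo-2-methylprop-1-ene
Product: 19 (1R,2S,3S)-3-{[(tert-butyldiphenylsilyl)oxy]methyl}-2-[(1S)-1-hydroxy-3-methylbut-3-en-1-yl]-3-methyl-1-(propan-2-yl)cyclopentan-1-ol
Conditions: In (powder), THF–H2O (1:1), rt
Reagents that add atoms: 3-bromo-2-methylprop-1-ene, CC(=C)CBr
Why: Barbier-type allylation with indium in aqueous THF tolerates the free tertiary hydroxyl, which binds the metal together with the aldehyde oxygen (Cram-chelate control); in the six-membered chelate the quaternary C6 shields one face of C1, and the methallyl group should add from the side of H10 to give the (1S) carbinol.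

Step 11
Reactants: 19 (1R,2S,3S)-3-{[(tert-butyldiphenylsilyl)oxy]methyl}-2-[(1S)-1-hydroxy-3-methylbut-3-en-1-yl]-3-methyl-1-(propan-2-yl)cyclopentan-1-ol; 20 4-methoxybenzoyl chloride
Product: 21 the C1 4-methoxybenzoate of 19, (1S)-1-[(1S,2S,5R)-2-{[(tert-butyldiphenylsilyl)oxy]methyl}-5-hydroxy-2-methyl-5-(propan-2-yl)cyclopentyl]-3-methylbut-3-en-1-yl 4-methoxybenzoate
Conditions: pyridine, DMAP (cat.), CH2Cl2, 0 °C → rt
Reagents that add atoms: 4-methoxybenzoyl chloride, COc1ccc(cc1)C(Cl)=O
Why: DMAP-catalysed acylation of the secondary alcohol; the tertiary C9 hydroxyl is too hindered to react, so the anisoate is placed at C1 alone and protects it for the rest of the route.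

Step 12
Reactants: 21 the C1 4-methoxybenzoate of 19
Product: 22 (1S)-1-[(1S,2S,5R)-5-hydroxy-2-(hydroxymethyl)-2-methyl-5-(propan-2-yl)cyclopentyl]-3-methylbut-3-en-1-yl 4-methoxybenzoate
Conditions: Bu4NF, AcOH, THF, rt
Reagents that add atoms: none
Why: Fluoride desilylation of the primary silyl ether; acetic acid buffers the alkoxide so that the aryl ester neither migrates nor cleaves.

Step 13
Reactants: 22 (1S)-1-[(1S,2S,5R)-5-hydroxy-2-(hydroxymethyl)-2-methyl-5-(propan-2-yl)cyclopentyl]-3-methylbut-3-en-1-yl 4-methoxybenzoate
Product: 23 (1S)-1-[(1S,2S,5R)-2-formyl-5-hydroxy-2-methyl-5-(propan-2-yl)cyclopentyl]-3-methylbut-3-en-1-yl 4-methoxybenzoate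
Conditions: Dess–Martin periodinane, pyridine, CH2Cl2, 0 °C → rt
Reagents that add atoms: none
Why: Dess–Martin oxidation of the only oxidisable alcohol; the aldehyde sits on the quaternary C6 and cannot epimerise, and a lactol with the C9 hydroxyl is excluded because the two groups lie on opposite faces of the ring.

Step 14
Reactants: 23 (1S)-1-[(1S,2S,5R)-2-formyl-5-hydroxy-2-methyl-5-(propan-2-yl)cyclopentyl]-3-methylbut-3-en-1-yl 4-methoxybenzoate; 24 vinylmagnesium bromide
Product: 25 (1S)-1-[(1S,2S,5R)-5-hydroxy-2-(1-hydroxyprop-2-en-1-yl)-2-methyl-5-(propan-2-yl)cyclopentyl]-3-methylbut-3-en-1-yl 4-methoxybenzoate, as a mixture of C5 epimers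
Conditions: THF, −78 °C
Reagents that add atoms: vinylmagnesium bromide, C=C[Mg]Br
Why: Grignard 1,2-addition; one equivalent is spent on the C9 hydroxyl, and at −78 °C the aldehyde should react far faster than the electron-rich aryl ester. C5 is formed without reliable control (the Felkin–Anh bias at the α-quaternary aldehyde is weak), and both epimers are carried on because C5 is reset in steps 16 and 17.

Step 15
Reactants: 25 the C5-epimeric vinyl carbinols
Product: 26 (3R,3aS,4S,8RS,8aS)-3,8-dihydroxy-6,8a-dimethyl-3-(propan-2-yl)-1,2,3,3a,4,5,8,8a-octahydroazulen-4-yl 4-methoxybenzoate (local numbering: 1-anisoyloxy-5,9-dihydroxy, C5 epimers)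
Conditions: second-generation Grubbs catalyst (5 mol %), CH2Cl2, 40 °C
Reagents that add atoms: none
Why: Ring-closing metathesis between the monosubstituted and the 1,1-disubstituted alkene closes the seven-membered ring with loss of ethene and gives the trisubstituted, necessarily cis, C3=C4 alkene; free hydroxyls and the aryl ester are tolerated, and no stereocentre is formed.

Step 16
Reactants: 26 the C5-epimeric bicyclic allylic alcohols
Product: 27 (3R,3aS,4S,8aS)-3-hydroxy-6,8a-dimethyl-8-oxo-3-(propan-2-yl)-1,2,3,3a,4,5,8,8a-octahydroazulen-4-yl 4-methoxybenzoate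
Conditions: Dess–Martin periodinane, pyridine, CH2Cl2, rt
Reagents that add atoms: none
Why: Dess–Martin oxidation converges both C5 epimers on one enone; the tertiary alcohol and the ester are inert, and C6 next to the ketone is quaternary.

Step 17
Reactants: 27 (3R,3aS,4S,8aS)-3-hydroxy-6,8a-dimethyl-8-oxo-3-(propan-2-yl)-1,2,3,3a,4,5,8,8a-octahydroazulen-4-yl 4-methoxybenzoate
Product: 28 (3R,3aS,4S,8S,8aS)-3,8-dihydroxy-6,8a-dimethyl-3-(propan-2-yl)-1,2,3,3a,4,5,8,8a-octahydroazulen-4-yl 4-methoxybenzoate
Conditions: NaBH4, CeCl3·7H2O, MeOH, −78 °C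
Reagents that add atoms: none
Why: Luche reduction gives clean 1,2-addition to the enone; in the trans-fused bicycle the angular C6 methyl is axial beside the carbonyl, so hydride should enter anti to it and leave the C5 hydroxyl cis to the methyl (5S in local numbering).

Step 18
Reactants: 28 (3R,3aS,4S,8S,8aS)-3,8-dihydroxy-6,8a-dimethyl-3-(propan-2-yl)-1,2,3,3a,4,5,8,8a-octahydroazulen-4-yl 4-methoxybenzoate
Product: 29 (3R,3aS,4S,8S,8aS)-8-(acetyloxy)-3-hydroxy-6,8a-dimethyl-3-(propan-2-yl)-1,2,3,3a,4,5,8,8a-octahydroazulen-4-yl 4-methoxybenzoate (target; local numbering 1S,5S,6S,9R,10S)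
Conditions: Ac2O, pyridine, DMAP (cat.), CH2Cl2, 0 °C → rt
Reagents that add atoms: acetic anhydride, CC(=O)OC(C)=O
Why: Acylation of the secondary allylic alcohol under mild basic conditions; the hindered tertiary C9 hydroxyl should stay free, and no stereocentre is touched.

## Compound list

1 | (R)-carvone, (5R)-2-methyl-5-(prop-1-en-2-yl)cyclohex-2-en-1-one | CC1=CC[C@H](CC1=O)C(C)=C | starting material
2 | benzyl chloromethyl ether | ClCOCc1ccccc1 | starting material
3 | lithium (5R)-2-methyl-5-(prop-1-en-2-yl)cyclohex-1-en-1-olate | CC1=C(O[Li])C[C@@H](CC1)C(C)=C | intermediate (not isolated)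
4 | (2R,5R)-2-[(benzyloxy)methyl]-2-methyl-5-(prop-1-en-2-yl)cyclohexan-1-one | O=C1C[C@H](C(C)=C)CC[C@]1(C)COCc1ccccc1 | intermediate
5 | (3R,6R)-6-[(benzyloxy)methyl]-6-methyl-3-(prop-1-en-2-yl)-2-(trifluoroacetyl)cyclohexan-1-one (enolised, C2 not configurationally fixed) | O=C1C(C(=O)C(F)(F)F)[C@H](C(C)=C)CC[C@]1(C)COCc1ccccc1 | intermediate (not isolated)
6 | (3S,6R)-6-[(benzyloxy)methyl]-2-diazo-6-methyl-3-(prop-1-en-2-yl)cyclohexan-1-one | O=C1C(=[N+]=[N-])[C@H](C(C)=C)CC[C@]1(C)COCc1ccccc1 | intermediate (key-step precursor)
7 | [(2S,5S)-2-[(benzyloxy)methyl]-2-methyl-5-(prop-1-en-2-yl)cyclopentylidene]methanone (ketene) | O=C=C1[C@H](C(C)=C)CC[C@]1(C)COCc1ccccc1 | intermediate (not isolated)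
8 | methyl (1R,2S,5R)-2-[(benzyloxy)methyl]-2-methyl-5-(prop-1-en-2-yl)cyclopentane-1-carboxylate (C10 epimer of 9) | COC(=O)[C@@H]1[C@H](C(C)=C)CC[C@]1(C)COCc1ccccc1 | intermediate (not isolated)
9 | methyl (1S,2S,5R)-2-[(benzyloxy)methyl]-2-methyl-5-(prop-1-en-2-yl)cyclopentane-1-carboxylate | COC(=O)[C@H]1[C@H](C(C)=C)CC[C@]1(C)COCc1ccccc1 | intermediate (key-step product)
10 | methyl (1S,2S,5S)-2-(hydroxymethyl)-2-methyl-5-(propan-2-yl)cyclopentane-1-carboxylate | COC(=O)[C@H]1[C@H](C(C)C)CC[C@]1(C)CO | intermediate
11 | methyl (1S,2S,5S)-2-{[(tert-butyldiphenylsilyl)oxy]methyl}-2-methyl-5-(propan-2-yl)cyclopentane-1-carboxylate | COC(=O)[C@H]1[C@H](C(C)C)CC[C@]1(C)CO[Si](c1ccccc1)(c1ccccc1)C(C)(C)C | intermediate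
12 | methyl (1S,2R,5S)-2-{[(tert-butyldiphenylsilyl)oxy]methyl}-2-methyl-1-(phenylselanyl)-5-(propan-2-yl)cyclopentane-1-carboxylate (Se cis to the C6 methyl and H9) | COC(=O)[C@]1([Se]c2ccccc2)[C@H](C(C)C)CC[C@]1(C)CO[Si](c1ccccc1)(c1ccccc1)C(C)(C)C | intermediate (not isolated)
13 | methyl (5S)-5-{[(tert-butyldiphenylsilyl)oxy]methyl}-5-methyl-2-(propan-2-yl)cyclopent-1-ene-1-carboxylate | COC(=O)C1=C(C(C)C)CC[C@]1(C)CO[Si](c1ccccc1)(c1ccccc1)C(C)(C)C | intermediate
14 | methyl (1R,2R,5R)-2-{[(tert-butyldiphenylsilyl)oxy]methyl}-2-methyl-5-(propan-2-yl)-6-oxabicyclo[3.1.0]hexane-1-carboxylate (epoxide oxygen cis to the C6 methyl) | COC(=O)[C@@]12[C@](O1)(C(C)C)CC[C@]2(C)CO[Si](c1ccccc1)(c1ccccc1)C(C)(C)C | intermediate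
15 | methyl (1S,2S,5R)-2-{[(tert-butyldiphenylsilyl)oxy]methyl}-5-hydroxy-2-methyl-5-(propan-2-yl)cyclopentane-1-carboxylate (ester cis to isopropyl) | COC(=O)[C@@H]1[C@](O)(C(C)C)CC[C@]1(C)CO[Si](c1ccccc1)(c1ccccc1)C(C)(C)C | intermediate
16 | (1S,2S,5R)-2-{[(tert-butyldiphenylsilyl)oxy]methyl}-5-hydroxy-2-methyl-5-(propan-2-yl)cyclopentane-1-carbaldehyde (C10 epimer of 17) | O=C[C@@H]1[C@](O)(C(C)C)CC[C@]1(C)CO[Si](c1ccccc1)(c1ccccc1)C(C)(C)C | intermediate (not isolated)
17 | (1R,2S,5R)-2-{[(tert-butyldiphenylsilyl)oxy]methyl}-5-hydroxy-2-methyl-5-(propan-2-yl)cyclopentane-1-carbaldehyde | O=C[C@H]1[C@](O)(C(C)C)CC[C@]1(C)CO[Si](c1ccccc1)(c1ccccc1)C(C)(C)C | intermediate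
18 | 3-bromo-2-methylprop-1-ene | CC(=C)CBr | starting material
19 | (1R,2S,3S)-3-{[(tert-butyldiphenylsilyl)oxy]methyl}-2-[(1S)-1-hydroxy-3-methylbut-3-en-1-yl]-3-methyl-1-(propan-2-yl)cyclopentan-1-ol | CC(C)(C)[Si](OC[C@@]1(C)CC[C@@](O)(C(C)C)[C@@H]1[C@@H](O)CC(C)=C)(c1ccccc1)c1ccccc1 | intermediate
20 | 4-methoxybenzoyl chloride | COc1ccc(cc1)C(Cl)=O | starting material
21 | (1S)-1-[(1S,2S,5R)-2-{[(tert-butyldiphenylsilyl)oxy]methyl}-5-hydroxy-2-methyl-5-(propan-2-yl)cyclopentyl]-3-methylbut-3-en-1-yl 4-methoxybenzoate | CC(C)(C)[Si](OC[C@@]1(C)CC[C@@](O)(C(C)C)[C@@H]1[C@@H](OC(=O)c1ccc(OC)cc1)CC(C)=C)(c1ccccc1)c1ccccc1 | intermediate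
22 | (1S)-1-[(1S,2S,5R)-5-hydroxy-2-(hydroxymethyl)-2-methyl-5-(propan-2-yl)cyclopentyl]-3-methylbut-3-en-1-yl 4-methoxybenzoate | OC[C@@]1(C)CC[C@@](O)(C(C)C)[C@@H]1[C@@H](OC(=O)c1ccc(OC)cc1)CC(C)=C | intermediate
23 | (1S)-1-[(1S,2S,5R)-2-formyl-5-hydroxy-2-methyl-5-(propan-2-yl)cyclopentyl]-3-methylbut-3-en-1-yl 4-methoxybenzoate | O=C[C@@]1(C)CC[C@@](O)(C(C)C)[C@@H]1[C@@H](OC(=O)c1ccc(OC)cc1)CC(C)=C | intermediate
24 | vinylmagnesium bromide | C=C[Mg]Br | starting material
25 | (1S)-1-[(1S,2S,5R)-5-hydroxy-2-(1-hydroxyprop-2-en-1-yl)-2-methyl-5-(propan-2-yl)cyclopentyl]-3-methylbut-3-en-1-yl 4-methoxybenzoate, mixture of C5 epimers | C=CC(O)[C@@]1(C)CC[C@@](O)(C(C)C)[C@@H]1[C@@H](OC(=O)c1ccc(OC)cc1)CC(C)=C | intermediate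
26 | (3R,3aS,4S,8RS,8aS)-3,8-dihydroxy-6,8a-dimethyl-3-(propan-2-yl)-1,2,3,3a,4,5,8,8a-octahydroazulen-4-yl 4-methoxybenzoate, mixture of C5 epimers | COc1ccc(C(=O)O[C@H]2CC(C)=CC(O)[C@@]3(C)CC[C@@](O)(C(C)C)[C@H]23)cc1 | intermediate
27 | (3R,3aS,4S,8aS)-3-hydroxy-6,8a-dimethyl-8-oxo-3-(propan-2-yl)-1,2,3,3a,4,5,8,8a-octahydroazulen-4-yl 4-methoxybenzoate | COc1ccc(C(=O)O[C@H]2CC(C)=CC(=O)[C@@]3(C)CC[C@@](O)(C(C)C)[C@H]23)cc1 | intermediate
28 | (3R,3aS,4S,8S,8aS)-3,8-dihydroxy-6,8a-dimethyl-3-(propan-2-yl)-1,2,3,3a,4,5,8,8a-octahydroazulen-4-yl 4-methoxybenzoate | COc1ccc(C(=O)O[C@H]2CC(C)=C[C@H](O)[C@@]3(C)CC[C@@](O)(C(C)C)[C@H]23)cc1 | intermediate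
29 | (3R,3aS,4S,8S,8aS)-8-(acetyloxy)-3-hydroxy-6,8a-dimethyl-3-(propan-2-yl)-1,2,3,3a,4,5,8,8a-octahydroazulen-4-yl 4-methoxybenzoate | COc1ccc(C(=O)O[C@H]2CC(C)=C[C@H](OC(C)=O)[C@@]3(C)CC[C@@](O)(C(C)C)[C@H]23)cc1 | target

## Step count and least certain steps

Total: 18 steps. Longest linear sequence: 18 steps from (R)-carvone 1; the route is fully linear.

**Step 3 (key step).** The excited diazo ketone may partly leave the concerted path and behave as a carbene: insertion into the O–H bond of methanol, a 1,2-hydride shift from C9 to an enone, or secondary photoreactions of the isopropenyl group. The equilibration at C10 may also be slow beside a quaternary centre.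
Fallback: a quasi-Favorskii (semibenzilic) ring contraction. Ketone 4 is brominated through its enolate (LiN(SiMe3)2, then N-bromosuccinimide) to (2S,3S,6R)-6-[(benzyloxy)methyl]-2-bromo-6-methyl-3-(prop-1-en-2-yl)cyclohexan-1-one F1, with the bromide equatorial and anti-periplanar to the C1–C6 bond of the target numbering. NaOMe in methanol then adds to the carbonyl and shifts the quaternary carbon onto the bromide-bearing carbon, and the same base equilibrates C10, returning to the route at ester 9.

**Step 1.** The hard chloromethyl ether may alkylate the enolate on oxygen, proton exchange may scramble the enolate, and the axial preference may be incomplete.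
Fallback: from 1, the same reduction with the enolate trapped by gaseous formaldehyde (reductive aldol) gives (2R,5R)-2-(hydroxymethyl)-2-methyl-5-(prop-1-en-2-yl)cyclohexan-1-one F2. Acid-catalysed benzylation with benzyl 2,2,2-trichloroacetimidate, which avoids a retro-aldol under base, returns to the route at ketone 4.

**Step 7.** The peracid may not distinguish the methyl from the silyloxymethyl arm well enough, so that oxygen is delivered to both faces.
Fallback: reagent control in place of substrate control. Enoate 13 is reduced with iBu2AlH to [(5S)-5-{[(tert-butyldiphenylsilyl)oxy]methyl}-5-methyl-2-(propan-2-yl)cyclopent-1-en-1-yl]methanol F3. Sharpless asymmetric epoxidation (Ti(OiPr)4, tBuOOH, and the diethyl tartrate enantiomer that delivers oxygen to the methyl face, L-(+) by the usual mnemonic) gives [(1S,2R,5R)-2-{[(tert-butyldiphenylsilyl)oxy]methyl}-2-methyl-5-(propan-2-yl)-6-oxabicyclo[3.1.0]hexan-1-yl]methanol F4. Two-stage oxidation (TEMPO/NaOCl, then NaClO2) gives (1R,2R,5R)-2-{[(tert-butyldiphenylsilyl)oxy]methyl}-2-methyl-5-(propan-2-yl)-6-oxabicyclo[3.1.0]hexane-1-carboxylic acid F5. Methylation with Me3SiCHN2 returns to the route at epoxy ester 14.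

**Step 9 (with the C10 outcome of step 8).** During base equilibration the free β-hydroxy aldehyde may undergo retro-aldol opening of the ring, which would scramble C9 on re-closure, or lose water. The very hindered ester may also be over-reduced or reduced slowly. If step 8 already protonates C10 from the other face, the DBU treatment changes nothing.
Fallback: block the hydroxyl during the base treatment. Ester 15 is silylated (Me3SiOTf, 2,6-lutidine) to methyl (1S,2S,5R)-2-{[(tert-butyldiphenylsilyl)oxy]methyl}-2-methyl-5-(propan-2-yl)-5-[(trimethylsilyl)oxy]cyclopentane-1-carboxylate F6. iBu2AlH gives the (1S,2S,5R)-carbaldehyde F7, and DBU gives its (1R,2S,5R) epimer F8. Methanolysis of the trimethylsilyl ether with pyridinium p-toluenesulfonate returns to the route at aldehyde 17.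

**Step 10.** Chelation may be incomplete in the aqueous medium, or the addition to an aldehyde flanked by two fully substituted carbons may be slow, so that the facial selectivity at C1 erodes.
Fallback: reagent control from the same aldehyde 17. Methallylboration with the enantiomer of B-(2-methylallyl)diisopinocampheylborane matched to the (1S) carbinol, followed by oxidative work-up, returns to the route at diol 19. No new compound is involved.

**Step 17.** The flexible seven-membered enone may let hydride approach syn to the angular methyl, giving poor facial selectivity at C5.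
Fallback: set C5 before the ring is closed. Carbinols 25 are oxidised with Dess–Martin periodinane to (1S)-1-[(1S,2S,5R)-2-acryloyl-5-hydroxy-2-methyl-5-(propan-2-yl)cyclopentyl]-3-methylbut-3-en-1-yl 4-methoxybenzoate F9. Corey–Bakshi–Shibata reduction, with the oxazaborolidine enantiomer that treats the quaternary carbon as the large group and the vinyl group as the small one, gives the (5S) carbinol, (1S)-1-[(1S,2S,5R)-5-hydroxy-2-[(1S)-1-hydroxyprop-2-en-1-yl]-2-methyl-5-(propan-2-yl)cyclopentyl]-3-methylbut-3-en-1-yl 4-methoxybenzoate F10. Ring-closing metathesis with the second-generation Grubbs catalyst returns to the route at alcohol 28.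

## Further compounds

F1 | step 3 | (2S,3S,6R)-6-[(benzyloxy)methyl]-2-bromo-6-methyl-3-(prop-1-en-2-yl)cyclohexan-1-one | O=C1[C@@H](Br)[C@H](C(C)=C)CC[C@]1(C)COCc1ccccc1
F2 | step 1 | (2R,5R)-2-(hydroxymethyl)-2-methyl-5-(prop-1-en-2-yl)cyclohexan-1-one | O=C1C[C@H](C(C)=C)CC[C@]1(C)CO
F3 | step 7 | [(5S)-5-{[(tert-butyldiphenylsilyl)oxy]methyl}-5-methyl-2-(propan-2-yl)cyclopent-1-en-1-yl]methanol | OCC1=C(C(C)C)CC[C@]1(C)CO[Si](c1ccccc1)(c1ccccc1)C(C)(C)C
F4 | step 7 | [(1S,2R,5R)-2-{[(tert-butyldiphenylsilyl)oxy]methyl}-2-methyl-5-(propan-2-yl)-6-oxabicyclo[3.1.0]hexan-1-yl]methanol | OC[C@@]12[C@](O1)(C(C)C)CC[C@]2(C)CO[Si](c1ccccc1)(c1ccccc1)C(C)(C)C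
F5 | step 7 | (1R,2R,5R)-2-{[(tert-butyldiphenylsilyl)oxy]methyl}-2-methyl-5-(propan-2-yl)-6-oxabicyclo[3.1.0]hexane-1-carboxylic acid | OC(=O)[C@@]12[C@](O1)(C(C)C)CC[C@]2(C)CO[Si](c1ccccc1)(c1ccccc1)C(C)(C)C
F6 | step 9 | methyl (1S,2S,5R)-2-{[(tert-butyldiphenylsilyl)oxy]methyl}-2-methyl-5-(propan-2-yl)-5-[(trimethylsilyl)oxy]cyclopentane-1-carboxylate | COC(=O)[C@@H]1[C@](O[Si](C)(C)C)(C(C)C)CC[C@]1(C)CO[Si](c1ccccc1)(c1ccccc1)C(C)(C)C
F7 | step 9 | (1S,2S,5R)-2-{[(tert-butyldiphenylsilyl)oxy]methyl}-2-methyl-5-(propan-2-yl)-5-[(trimethylsilyl)oxy]cyclopentane-1-carbaldehyde | O=C[C@@H]1[C@](O[Si](C)(C)C)(C(C)C)CC[C@]1(C)CO[Si](c1ccccc1)(c1ccccc1)C(C)(C)C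
F8 | step 9 | (1R,2S,5R)-2-{[(tert-butyldiphenylsilyl)oxy]methyl}-2-methyl-5-(propan-2-yl)-5-[(trimethylsilyl)oxy]cyclopentane-1-carbaldehyde | O=C[C@H]1[C@](O[Si](C)(C)C)(C(C)C)CC[C@]1(C)CO[Si](c1ccccc1)(c1ccccc1)C(C)(C)C
F0 | step 10 | none | none
F9 | step 17 | (1S)-1-[(1S,2S,5R)-2-acryloyl-5-hydroxy-2-methyl-5-(propan-2-yl)cyclopentyl]-3-methylbut-3-en-1-yl 4-methoxybenzoate | C=CC(=O)[C@@]1(C)CC[C@@](O)(C(C)C)[C@@H]1[C@@H](OC(=O)c1ccc(OC)cc1)CC(C)=C
F10 | step 17 | (1S)-1-[(1S,2S,5R)-5-hydroxy-2-[(1S)-1-hydroxyprop-2-en-1-yl]-2-methyl-5-(propan-2-yl)cyclopentyl]-3-methylbut-3-en-1-yl 4-methoxybenzoate | C=C[C@H](O)[C@@]1(C)CC[C@@](O)(C(C)C)[C@@H]1[C@@H](OC(=O)c1ccc(OC)cc1)CC(C)=C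
A1 | alternative 1 | (4S)-4-methyl-4-{2-[2-(propan-2-yl)-1,3-dioxolan-2-yl]ethyl}cyclopentane-1,3-dione | O=C1CC(=O)[C@@](C)(CCC2(C(C)C)OCCO2)C1
A2 | alternative 1 | allene (propa-1,2-diene) | C=C=C
A3 | alternative 1 | (6S)-6-methyl-3-methylidene-6-{2-[2-(propan-2-yl)-1,3-dioxolan-2-yl]ethyl}cycloheptane-1,5-dione | O=C1CC(=C)CC(=O)[C@@](C)(CCC2(C(C)C)OCCO2)C1
A4 | alternative 2 | 3-(dimethoxymethyl)cyclopent-2-en-1-one | O=C1CCC(C(OC)OC)=C1
A5 | alternative 2 | (3Z)-4-iodo-3-methylbut-3-enal | O=CC/C(C)=C\I
A6 | alternative 2 | (2S,3S)-3-(dimethoxymethyl)-2-[(1S,3Z)-1-hydroxy-4-iodo-3-methylbut-3-en-1-yl]-3-methylcyclopentan-1-one | O[C@@H](C/C(C)=C\I)[C@H]1C(=O)CC[C@]1(C)C(OC)OC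
A7 | alternative 3 | cis-divinylcyclopropane: one ring carbon with methyl and (Z)-2-acetoxyvinyl, the other with tert-butyldimethylsilyloxy and 2-methyl-5-(propan-2-yl)-5-(trimethylsilyloxy)cyclopent-1-en-1-yl, the two alkenyl arms cis | CC(=O)O/C=C\[C@@]1(C)C[C@@]1(O[Si](C)(C)C(C)(C)C)C1=C(C)CC[C@@]1(O[Si](C)(C)C)C(C)C
A8 | alternative 3 | bicyclic cyclohepta-1,4-diene with C1 tert-butyldimethylsilyl enol ether (C1=C10), C3=C4, C5 acetate, C6 methyl, C9 trimethylsilyloxy and isopropyl | CC(C)(C)[Si](C)(C)OC1=C2[C@](O[Si](C)(C)C)(C(C)C)CC[C@]2(C)[C@@H](OC(C)=O)C=C(C)C1
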